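**Retrosynthetic overview**

1. Target 21 ⇐ primary alcohol 19 ⇐ naphthylmethyl (NAP) ether 18 ⇐ 3,6-dihydro-1,2-dioxin 17, which carries the chain on C6 as a conjugated enyne; one diimide step saturates ring C4=C5 and the side-chain C≡C.
2. Key disconnection of 17 (formal [3+3] annulation): bonds C3–C4 and O1–C6 are cut, giving α-methoxy hydroperoxide 15 (atoms C3, O2, O1) and tertiary carbinol 10 (atoms C4, C5, C6).
3. Enabling feature: in the 1,2-dioxane ring (O1, O2, C3–C6) the fully substituted C6 is bonded to O1; with its chain drawn as an alkyne and C4=C5 as a (Z)-vinylsilane it is a cation site stabilised twice (allyl and propargyl). C3, bonded to O2, is an acetal-level carbon, i.e. a latent peroxycarbenium ion.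
4. 10 ⇐ ynone 5 (from farnesol 1 via farnesal 2 and enyne 3) + (Z)-silylvinyl bromide 8; 15 ⇐ (R)-Roche ester 11 (protection, half-reduction, acetal, perhydrolysis).
5. Ring order: the only ring, the dioxane, is closed as its 3,6-dihydro form in step 10 and saturated in step 11.

Key step: step 10

Remark: the ring is numbered O1, O2, C3 (carrying the propanoic acid), C4, C5, C6 (quaternary). The acetal carbon in 15 and 16 and the carbinol carbon (later C6) in 10 and 16 are deliberately unassigned mixtures.

**Route**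

Step 1
Reactants: 1 (2E,6E)-farnesol
Product: 2 (2E,6E)-3,7,11-trimethyldodeca-2,6,10-trienal
Conditions: TEMPO (cat.), PhI(OAc)2, CH2Cl2, rt
Reagents that add atoms: none
Why: The oxoammonium (TEMPO) oxidation of the primary allylic alcohol stops at the enal and should leave the trisubstituted alkenes and the 2E geometry untouched.

Step 2
Reactants: 2 (2E,6E)-3,7,11-trimethyldodeca-2,6,10-trienal
Product: 3 (3E,7E)-4,8,12-trimethyltrideca-3,7,11-trien-1-yne
Conditions: Me3SiCHN2, LiN(i-Pr)2, THF, −78 °C; then 2, −78 °C to rt; H2O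
Reagents that add atoms: trimethylsilyldiazomethane C[Si](C)(C)C=[N+]=[N-]
Why: Colvin rearrangement: the lithiated silyldiazomethane adds to the aldehyde, Me3SiOLi and N2 are lost and a 1,2-hydrogen shift should give the terminal alkyne with the E geometry of the enyne retained.

Step 3
Reactants: 3 (3E,7E)-4,8,12-trimethyltrideca-3,7,11-trien-1-yne
Product: 5 (5E,9E)-6,10,14-trimethylpentadeca-5,9,13-trien-3-yn-2-one, via lithium acetylide 4 (not isolated)
Conditions: n-BuLi, THF, −78 °C; MeC(O)N(OMe)Me, −78 to 0 °C; H2O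
Reagents that add atoms: N-methoxy-N-methylacetamide CON(C)C(C)=O
Why: Weinreb ketone synthesis: the chelated tetrahedral adduct is stable until work-up, so the acetylide should be acylated once to the methyl ynone.

Step 4
Reactants: 6 (E)-1,2-bis(trimethylsilyl)ethene
Product: 8 (Z)-(2-bromoethenyl)trimethylsilane, via meso-dibromide 7 (not isolated)
Conditions: Br2, CH2Cl2, −78 °C; NaOMe, MeOH, 0 °C
Reagents that add atoms: bromine BrBr
Why: Bromodesilylation of a vinylsilane: anti addition of bromine followed by anti elimination of bromide and silicon inverts the alkene geometry, so the E-disilylethene should give the Z-bromovinylsilane.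

Step 5
Reactants: 8 (Z)-(2-bromoethenyl)trimethylsilane; 5 (5E,9E)-6,10,14-trimethylpentadeca-5,9,13-trien-3-yn-2-one
Product: 10 rac-(1Z,6E,10E)-3,7,11,15-tetramethyl-1-(trimethylsilyl)hexadeca-1,6,10,14-tetraen-4-yn-3-ol, via (Z)-silylvinyllithium 9 (not isolated)
Conditions: t-BuLi (2 equiv), Et2O, −78 °C; then 5, −78 °C; H2O
Reagents that add atoms: none
Why: Bromine–lithium exchange proceeds with retention of the Z geometry and the hard vinyllithium should add 1,2 to the ynone carbonyl; the carbinol carbon (later C6) is made racemic on purpose because it is re-ionised in step 10.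

Step 6
Reactants: 11 methyl (2R)-3-hydroxy-2-methylpropanoate
Product: 12 methyl (2R)-2-methyl-3-(naphthalen-2-ylmethoxy)propanoate
Conditions: 2-(bromomethyl)naphthalene, Ag2O, CH2Cl2, rt, dark
Reagents that add atoms: 2-(bromomethyl)naphthalene BrCc1ccc2ccccc2c1
Why: Ag2O-mediated Williamson etherification is non-basic, so the β-hydroxy ester should be alkylated without retro-Michael loss or racemisation of the methyl-bearing stereocentre.

Step 7
Reactants: 12 methyl (2R)-2-methyl-3-(naphthalen-2-ylmethoxy)propanoate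
Product: 13 (2R)-2-methyl-3-(naphthalen-2-ylmethoxy)propanal
Conditions: i-Bu2AlH, CH2Cl2, −78 °C; Rochelle salt
Reagents that add atoms: none
Why: Low-temperature i-Bu2AlH half-reduction: the tetrahedral aluminium hemiacetal survives at −78 °C and collapses to the aldehyde only on work-up, which should keep the α-stereocentre intact.

Step 8
Reactants: 13 (2R)-2-methyl-3-(naphthalen-2-ylmethoxy)propanal
Product: 14 2-{[(2R)-3,3-dimethoxy-2-methylpropoxy]methyl}naphthalene
Conditions: HC(OMe)3, PPTS (cat.), CH2Cl2, rt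
Reagents that add atoms: trimethyl orthoformate COC(OC)OC
Why: Acid-catalysed acetalisation with the orthoformate as methoxy donor and water scavenger, under conditions too mild to enolise the aldehyde.

Step 9
Reactants: 14 2-{[(2R)-3,3-dimethoxy-2-methylpropoxy]methyl}naphthalene
Product: 15 2-{[(2R)-3-hydroperoxy-3-methoxy-2-methylpropoxy]methyl}naphthalene
Conditions: H2O2 (anhydrous, Et2O), camphorsulfonic acid (cat.), 0 °C
Reagents that add atoms: hydrogen peroxide OO
Why: Acid-catalysed acetal–hydroperoxide exchange (perhydrolysis through the oxocarbenium ion) should replace one methoxy group by OOH, the reaction type that turns 2,2-dimethoxypropane into 2-methoxyprop-2-yl hydroperoxide.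

Step 10
Reactants: 15 2-{[(2R)-3-hydroperoxy-3-methoxy-2-methylpropoxy]methyl}naphthalene; 10 rac-(1Z,6E,10E)-3,7,11,15-tetramethyl-1-(trimethylsilyl)hexadeca-1,6,10,14-tetraen-4-yn-3-ol
Product: 17 2-{[(2R)-2-{(3S,6R)-6-methyl-6-[(3E,7E)-4,8,12-trimethyltrideca-3,7,11-trien-1-yn-1-yl]-3,6-dihydro-1,2-dioxin-3-yl}propoxy]methyl}naphthalene, via mixed peroxyacetal 16 (not isolated)
Conditions: BF3·OEt2 (cat.), 4 Å MS, CH2Cl2, −40 °C; then SnCl4, 2,6-di-tert-butyl-4-methylpyridine, −78 to −40 °C
Reagents that add atoms: none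
Why: Proposed new method: catalytic BF3 ionises carbinol 10 to a C6 cation that is both allylic and propargylic and the OOH group of 15 traps it (closest known type: acid-catalysed tert-alkylation of hydroperoxides by tertiary alcohols), forming O1–C6 in mixed peroxyacetal 16; SnCl4 then ionises the acetal C–OMe bond to a peroxycarbenium ion (known for monoperoxyacetals, which are captured by allylsilanes and enol silanes), the silicon-bearing carbon of the vinylsilane attacks it to form C3–C4, and the β-silyl cation loses Me3Si+ (trapped as Me3SiOMe) to leave the C4=C5 bond. The one ring formed, the 3,6-dihydro-1,2-dioxin, is closed 6-endo through a chair-like transition state, the closest known ring closure being the vinylsilane-terminated oxocarbenium (silyl-Prins) cyclisation to dihydropyrans. C3 is set by the neighbouring (R)-methyl-bearing carbon: SnCl4 is expected to chelate the acetal methoxy and the naphthylmethyl ether oxygens, and the tethered vinylsilane displaces the chelated methoxide from the face away from the methyl group (Cram-chelate sense), which gives the anti relation between the side-chain methyl and the C3–O2 bond, whereas a free ion would follow Felkin–Anh to the syn epimer. C6 is set relative to C3 under Curtin–Hammett control because the doubly stabilised C6–O1 bond should re-ionise reversibly: in the chair the C3 side chain is equatorial, the Z-vinylsilane places SiMe3 axial on C4 (as β-silicon stabilisation requires), and only the rod-like alkynyl group tolerates the 1,3-diaxial position on C6, so methyl is equatorial and the chain ends cis to the C3 substituent. The step needs chemoselectivity over three trisubstituted alkenes and the enyne, which is secured by the intramolecular six-ring closure onto a vinylsilane more nucleophilic than an alkene and by the hindered pyridine that buffers protic acid.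

Step 11
Reactants: 17 2-{[(2R)-2-{(3S,6R)-6-methyl-6-[(3E,7E)-4,8,12-trimethyltrideca-3,7,11-trien-1-yn-1-yl]-3,6-dihydro-1,2-dioxin-3-yl}propoxy]methyl}naphthalene
Product: 18 2-{[(2R)-2-{(3S,6S)-6-methyl-6-[(3E,7E)-4,8,12-trimethyltrideca-3,7,11-trien-1-yl]-1,2-dioxan-3-yl}propoxy]methyl}naphthalene
Conditions: KO2CN=NCO2K (excess, in portions), AcOH, MeOH/CH2Cl2, 0 °C to rt
Reagents that add atoms: none
Why: Diimide reduction: concerted syn transfer of H2 should saturate the cis ring alkene and the alkyne (through its cis-alkene) much faster than the trisubstituted alkenes, and it leaves the O–O bond, the naphthyl group and the three stereocentres alone.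

Step 12
Reactants: 18 2-{[(2R)-2-{(3S,6S)-6-methyl-6-[(3E,7E)-4,8,12-trimethyltrideca-3,7,11-trien-1-yl]-1,2-dioxan-3-yl}propoxy]methyl}naphthalene
Product: 19 (2R)-2-{(3S,6S)-6-methyl-6-[(3E,7E)-4,8,12-trimethyltrideca-3,7,11-trien-1-yl]-1,2-dioxan-3-yl}propan-1-ol
Conditions: DDQ, CH2Cl2/pH 7 buffer, 0 °C to rt
Reagents that add atoms: none
Why: Oxidative cleavage of the electron-rich naphthylmethyl ether by hydride abstraction and hydrolysis, a non-reducing deprotection that should spare the peroxide and the trisubstituted alkenes.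

Step 13
Reactants: 19 (2R)-2-{(3S,6S)-6-methyl-6-[(3E,7E)-4,8,12-trimethyltrideca-3,7,11-trien-1-yl]-1,2-dioxan-3-yl}propan-1-ol
Product: 21 (2S)-2-{(3S,6S)-6-methyl-6-[(3E,7E)-4,8,12-trimethyltrideca-3,7,11-trien-1-yl]-1,2-dioxan-3-yl}propanoic acid, via aldehyde 20 (not isolated)
Conditions: TEMPO (cat.), PhI(OAc)2, MeCN/H2O, rt
Reagents that add atoms: water O
Why: Oxoammonium oxidation in wet acetonitrile takes the alcohol through aldehyde 20 and its hydrate to the acid under neutral to mildly acidic conditions, avoiding base that would epimerise the side-chain stereocentre or open the ring by retro-oxa-Michael reaction.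

**Compound list**

1 | (2E,6E)-farnesol | CC(C)=CCC/C(C)=C/CC/C(C)=C/CO | starting material
2 | (2E,6E)-3,7,11-trimethyldodeca-2,6,10-trienal | CC(C)=CCC/C(C)=C/CC/C(C)=C/C=O | intermediate
3 | (3E,7E)-4,8,12-trimethyltrideca-3,7,11-trien-1-yne | CC(C)=CCC/C(C)=C/CC/C(C)=C/C#C | intermediate
4 | lithium (3E,7E)-4,8,12-trimethyltrideca-3,7,11-trien-1-yn-1-ide | CC(C)=CCC/C(C)=C/CC/C(C)=C/C#C[Li] | intermediate
5 | (5E,9E)-6,10,14-trimethylpentadeca-5,9,13-trien-3-yn-2-one | CC(C)=CCC/C(C)=C/CC/C(C)=C/C#CC(C)=O | intermediate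
6 | (E)-1,2-bis(trimethylsilyl)ethene | C[Si](C)(C)/C=C/[Si](C)(C)C | starting material
7 | (1R,2S)-1,2-dibromo-1,2-bis(trimethylsilyl)ethane (meso) | C[Si](C)(C)[C@H](Br)[C@H](Br)[Si](C)(C)C | intermediate
8 | (Z)-(2-bromoethenyl)trimethylsilane | C[Si](C)(C)/C=C\Br | intermediate
9 | (Z)-[2-(trimethylsilyl)ethenyl]lithium | C[Si](C)(C)/C=C\[Li] | intermediate
10 | rac-(1Z,6E,10E)-3,7,11,15-tetramethyl-1-(trimethylsilyl)hexadeca-1,6,10,14-tetraen-4-yn-3-ol | CC(C)=CCC/C(C)=C/CC/C(C)=C/C#CC(C)(O)/C=C\[Si](C)(C)C | intermediate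
11 | methyl (2R)-3-hydroxy-2-methylpropanoate | COC(=O)[C@H](C)CO | starting material
12 | methyl (2R)-2-methyl-3-(naphthalen-2-ylmethoxy)propanoate | COC(=O)[C@H](C)COCc1ccc2ccccc2c1 | intermediate
13 | (2R)-2-methyl-3-(naphthalen-2-ylmethoxy)propanal | O=C[C@H](C)COCc1ccc2ccccc2c1 | intermediate
14 | 2-{[(2R)-3,3-dimethoxy-2-methylpropoxy]methyl}naphthalene | COC(OC)[C@H](C)COCc1ccc2ccccc2c1 | intermediate
15 | 2-{[(2R)-3-hydroperoxy-3-methoxy-2-methylpropoxy]methyl}naphthalene (both epimers at the acetal carbon) | COC(OO)[C@H](C)COCc1ccc2ccccc2c1 | intermediate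
16 | 2-{[(2R)-3-methoxy-2-methyl-3-{[(1Z,6E,10E)-3,7,11,15-tetramethyl-1-(trimethylsilyl)hexadeca-1,6,10,14-tetraen-4-yn-3-yl]peroxy}propoxy]methyl}naphthalene (mixture at the acetal and tertiary carbons) | CC(C)=CCC/C(C)=C/CC/C(C)=C/C#CC(C)(OOC(OC)[C@H](C)COCc1ccc2ccccc2c1)/C=C\[Si](C)(C)C | intermediate
17 | 2-{[(2R)-2-{(3S,6R)-6-methyl-6-[(3E,7E)-4,8,12-trimethyltrideca-3,7,11-trien-1-yn-1-yl]-3,6-dihydro-1,2-dioxin-3-yl}propoxy]methyl}naphthalene | CC(C)=CCC/C(C)=C/CC/C(C)=C/C#C[C@@]1(C)C=C[C@@H]([C@H](C)COCc2ccc3ccccc3c2)OO1 | intermediate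
18 | 2-{[(2R)-2-{(3S,6S)-6-methyl-6-[(3E,7E)-4,8,12-trimethyltrideca-3,7,11-trien-1-yl]-1,2-dioxan-3-yl}propoxy]methyl}naphthalene | CC(C)=CCC/C(C)=C/CC/C(C)=C/CC[C@@]1(C)CC[C@@H]([C@H](C)COCc2ccc3ccccc3c2)OO1 | intermediate
19 | (2R)-2-{(3S,6S)-6-methyl-6-[(3E,7E)-4,8,12-trimethyltrideca-3,7,11-trien-1-yl]-1,2-dioxan-3-yl}propan-1-ol | CC(C)=CCC/C(C)=C/CC/C(C)=C/CC[C@@]1(C)CC[C@@H]([C@H](C)CO)OO1 | intermediate
20 | (2S)-2-{(3S,6S)-6-methyl-6-[(3E,7E)-4,8,12-trimethyltrideca-3,7,11-trien-1-yl]-1,2-dioxan-3-yl}propanal | CC(C)=CCC/C(C)=C/CC/C(C)=C/CC[C@@]1(C)CC[C@@H]([C@H](C)C=O)OO1 | intermediate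
21 | (2S)-2-{(3S,6S)-6-methyl-6-[(3E,7E)-4,8,12-trimethyltrideca-3,7,11-trien-1-yl]-1,2-dioxan-3-yl}propanoic acid | CC(C)=CCC/C(C)=C/CC/C(C)=C/CC[C@@]1(C)CC[C@@H]([C@H](C)C(=O)O)OO1 | target

**Step count**

Total steps: 13. Longest linear sequence: 8 steps (1, 2, 3, 5, 10, 11, 12, 13; the branch 6, 7, 8, 9, 10, 11, 12, 13 is equally long).

**Steps most likely to fail**

1. Step 10 (the step that carries the label "Proposed new method:").
 - What may go wrong: loss of facial control at C3 if the peroxycarbenium ion reacts as a free, non-chelated ion in the Felkin–Anh sense.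
 - What may go wrong: diversion of the C6 cation by capture at the alkyne terminus or by loss of a methyl proton.
 - What may go wrong: acid-induced cyclisation of the polyene chain.
 - Fallback (known reactions only; the ring is then closed through O2–C3 after O1–C6; it sets out from 13 and rejoins at 18): the dianion of 3-methylbut-3-en-1-ol (n-BuLi, TMEDA) is alkylated with commercial (2E,6E)-farnesyl bromide to give (6E,10E)-7,11,15-trimethyl-3-methylidenehexadeca-6,10,14-trien-1-ol F1. An Appel reaction (CBr4, PPh3) gives (6E,10E)-1-bromo-7,11,15-trimethyl-3-methylidenehexadeca-6,10,14-triene F2. Barbier addition (Mg, THF) of F2 to aldehyde 13 gives the secondary alcohol (2R,9E,13E)-2,10,14,18-tetramethyl-6-methylidene-1-(naphthalen-2-ylmethoxy)nonadeca-9,13,17-trien-3-ol F3 as a mixture of C3 epimers, and Dess–Martin oxidation gives the ketone (2R,9E,13E)-2,10,14,18-tetramethyl-6-methylidene-1-(naphthalen-2-ylmethoxy)nonadeca-9,13,17-trien-3-one F4. Chelation-controlled reduction with Zn(BH4)2, hydride entering anti to the methyl group of the chelate, should give the (2R,3R)-alcohol F5, which is mesylated (MsCl, Et3N) to the (2R,3R)-methanesulfonate F6. Isayama–Mukaiyama hydroperoxysilylation (Co(acac)2, O2, Et3SiH) of the 1,1-disubstituted alkene, which reacts before the trisubstituted ones, gives the tertiary triethylsilyl peroxide F7 as a mixture of C6 epimers. Bu4NF-induced desilylative 6-exo-tet ring closure then displaces the mesylate with inversion at C3 and should give 18 together with its C6 epimer, to be separated by chromatography.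

2. Step 5.
 - What may go wrong: enolisation of the methyl ynone by the basic vinyllithium, partial Z to E isomerisation of the vinyl anion, or conjugate addition.
 - Fallback (the C6–alkynyl bond is formed instead of the C6–vinyl bond; it sets out from 3 and rejoins at 10): commercial 4-(trimethylsilyl)but-3-yn-2-one is semihydrogenated (H2, Pd/CaCO3 poisoned with Pb(OAc)2, quinoline) to (Z)-4-(trimethylsilyl)but-3-en-2-one F8. Acetylide 4 (from 3 and n-BuLi) is added to it at −78 °C in the presence of CeCl3 to give 10; steps 3 and 4 are then not needed.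

3. Step 9.
 - What may go wrong: exchange of both methoxy groups, premature ionisation back to the aldehyde, or epimerisation next to the acetal carbon during the acid treatment.
 - Fallback (a different peroxide precursor; it sets out from 13 and rejoins at 17): aldehyde 13 is condensed with H2O2 under Re2O7 catalysis in MeCN to the geminal dihydroperoxide 2-{[(2R)-3,3-dihydroperoxy-2-methylpropoxy]methyl}naphthalene F9. F9 replaces 15 in step 10, one OOH group being alkylated at C6 while the other serves as the leaving group on C3.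

**Further compounds**

F1 | step 10 | (6E,10E)-7,11,15-trimethyl-3-methylidenehexadeca-6,10,14-trien-1-ol | CC(C)=CCC/C(C)=C/CC/C(C)=C/CCC(=C)CCO
F2 | step 10 | (6E,10E)-1-bromo-7,11,15-trimethyl-3-methylidenehexadeca-6,10,14-triene | CC(C)=CCC/C(C)=C/CC/C(C)=C/CCC(=C)CCBr
F3 | step 10 | (2R,9E,13E)-2,10,14,18-tetramethyl-6-methylidene-1-(naphthalen-2-ylmethoxy)nonadeca-9,13,17-trien-3-ol (C3 epimers) | CC(C)=CCC/C(C)=C/CC/C(C)=C/CCC(=C)CCC(O)[C@H](C)COCc1ccc2ccccc2c1
F4 | step 10 | (2R,9E,13E)-2,10,14,18-tetramethyl-6-methylidene-1-(naphthalen-2-ylmethoxy)nonadeca-9,13,17-trien-3-one | CC(C)=CCC/C(C)=C/CC/C(C)=C/CCC(=C)CCC(=O)[C@H](C)COCc1ccc2ccccc2c1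
F5 | step 10 | (2R,3R,9E,13E)-2,10,14,18-tetramethyl-6-methylidene-1-(naphthalen-2-ylmethoxy)nonadeca-9,13,17-trien-3-ol | CC(C)=CCC/C(C)=C/CC/C(C)=C/CCC(=C)CC[C@@H](O)[C@H](C)COCc1ccc2ccccc2c1
F6 | step 10 | (2R,3R,9E,13E)-2,10,14,18-tetramethyl-6-methylidene-1-(naphthalen-2-ylmethoxy)nonadeca-9,13,17-trien-3-yl methanesulfonate | CC(C)=CCC/C(C)=C/CC/C(C)=C/CCC(=C)CC[C@@H](OS(C)(=O)=O)[C@H](C)COCc1ccc2ccccc2c1
F7 | step 10 | (2R,3R,9E,13E)-2,6,10,14,18-pentamethyl-1-(naphthalen-2-ylmethoxy)-6-[(triethylsilyl)peroxy]nonadeca-9,13,17-trien-3-yl methanesulfonate (C6 epimers) | CC(C)=CCC/C(C)=C/CC/C(C)=C/CCC(C)(OO[Si](CC)(CC)CC)CC[C@@H](OS(C)(=O)=O)[C@H](C)COCc1ccc2ccccc2c1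
F8 | step 5 | (Z)-4-(trimethylsilyl)but-3-en-2-one | CC(=O)/C=C\[Si](C)(C)C
F9 | step 9 | 2-{[(2R)-3,3-dihydroperoxy-2-methylpropoxy]methyl}naphthalene | OOC(OO)[C@H](C)COCc1ccc2ccccc2c1
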